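**Plan**

Positions are named as in germacranes: C1=C10 (C14 on C10), C4=C5 (C15 on C4), stereocentres C6–C9, acrylate carbons C11–C13.
Retrosynthesis: the lactone bond O6–C12 and the ring bond C5–C6 are cut together. C6 is at once the alkoxy carbon of the five-membered lactone and the allylic carbon next to the Z alkene C4=C5 of the ten-membered ring, so a C5 alkenyl metal adding to a C6 aldehyde closes the carbocycle and frees the alkoxide that closes the lactone on the C12 ester. Then C7–C8 (2-carboxyallylation), C1=C10 (aldol condensation) and C3–C4 (carbocupration of propyne) are cut.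
Forward: Normant carbocupration gives the Z C4=C5 iodide; aldol/elimination on a chiral-pool dioxolane ester adds C9, C10 and C14; an indium Barbier reaction with a Morita–Baylis–Hillman bromide adds C6, C7 and C11–C13; a Nozaki–Hiyama–Kishi ring closure with lactonisation in the same flask ends the skeleton.
Stereochemistry: C9 from the R dioxolane ester; C8 by Felkin–Anh addition anti to the C9 silyloxy group; C7 by the chair transition state of the allylindium (7,8-syn); C6 in the ring closure under control of C7 and C8; C4=C5 from syn carbocupration, C1=C10 from E1cB elimination.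
Helpers: the C9 triethylsilyl ether (steric control, later exchanged for acetate) and the C8 tert-butyldimethylsilyl ether (keeps O8 off the C12 ester, removed in step 19).

Key step: step 18

Assumption: the dioxolane ester 8 is purchased as its R enantiomer (chiral pool).

**Route**

Step 1
Reactants: 1 2-(2-bromoethyl)-1,3-dioxolane; 2 propyne
Product: 6 2-[(3Z)-4-iodo-3-methylbut-3-en-1-yl]-1,3-dioxolane, via Grignard reagent 3 (not isolated), via alkylcopper 4 (not isolated), via alkenylcopper 5 (not isolated)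
Conditions: Mg, THF, rt; CuBr·SMe2, Et2O/Me2S, −45 °C; propyne, −25 °C; I2, −50 → 0 °C
Reagents that add atoms: magnesium, [Mg] (in 3); CuBr·SMe2, Br[Cu].CSC (in 4, 5); iodine, [I][I] (in 6)
Why: Normant carbocupration: the alkylcopper adds syn across propyne with copper on the terminal carbon, and iodinolysis with retention places iodine cis to the chain, which fixes the Z geometry of C4=C5.

Step 2
Reactants: 6 2-[(3Z)-4-iodo-3-methylbut-3-en-1-yl]-1,3-dioxolane
Product: 7 (4Z)-5-iodo-4-methylpent-4-enal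
Conditions: 1 M aq. HCl, THF, rt
Reagents that add atoms: water, O
Why: Acid-catalysed acetal hydrolysis frees the C1 aldehyde and leaves the alkenyl iodide untouched.

Step 3
Reactants: 8 methyl 2-[(4R)-2,2-dimethyl-1,3-dioxolan-4-yl]acetate; 7 (4Z)-5-iodo-4-methylpent-4-enal
Product: 10 methyl (6Z)-2-[(4R)-2,2-dimethyl-1,3-dioxolan-4-yl]-3-hydroxy-7-iodo-6-methylhept-6-enoate (C2/C3 diastereomer mixture), via lithium enolate 9 (not isolated)
Conditions: LiN(i-Pr)2, THF, −78 °C; then 7, −78 °C; AcOH quench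
Reagents that add atoms: LiN(i-Pr)2, [Li]N(C(C)C)C(C)C (in 9)
Why: Aldol addition of the lithium ester enolate, kept at −78 °C so that the β-oxygen of the dioxolane is not eliminated, joins C10 to C1; the two new stereocentres are removed in step 4 and need no control.

Step 4
Reactants: 10 methyl (6Z)-2-[(4R)-2,2-dimethyl-1,3-dioxolan-4-yl]-3-hydroxy-7-iodo-6-methylhept-6-enoate
Product: 12 methyl (2E,6Z)-2-[(4R)-2,2-dimethyl-1,3-dioxolan-4-yl]-7-iodo-6-methylhepta-2,6-dienoate, via mesylate 11 (not isolated)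
Conditions: MsCl, Et3N, CH2Cl2, 0 °C; then DBU, 0 °C → rt
Reagents that add atoms: methanesulfonyl chloride, CS(=O)(=O)Cl (in 11)
Why: Mesylation and E1cB elimination should give the conjugated ester with the chain trans to the ester group (the tiglate-type geometry favoured in the enolate-like transition state), that is cis to C9 as the C1=C10 alkene of the target requires.

Step 5
Reactants: 12 methyl (2E,6Z)-2-[(4R)-2,2-dimethyl-1,3-dioxolan-4-yl]-7-iodo-6-methylhepta-2,6-dienoate
Product: 13 (2Z,6Z)-2-[(4R)-2,2-dimethyl-1,3-dioxolan-4-yl]-7-iodo-6-methylhepta-2,6-dien-1-ol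
Conditions: i-Bu2AlH, CH2Cl2, −78 °C; aq. potassium sodium tartrate work-up
Reagents that add atoms: none
Why: 1,2-Reduction of the conjugated ester gives the C14 allylic alcohol, with acetal and alkenyl iodide inert at −78 °C.

Step 6
Reactants: 13 (2Z,6Z)-2-[(4R)-2,2-dimethyl-1,3-dioxolan-4-yl]-7-iodo-6-methylhepta-2,6-dien-1-ol
Product: 14 (2Z,6Z)-2-[(4R)-2,2-dimethyl-1,3-dioxolan-4-yl]-7-iodo-6-methylhepta-2,6-dien-1-yl 3-methylbutanoate
Conditions: 3-methylbutanoyl chloride, pyridine, DMAP (cat.), CH2Cl2, 0 °C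
Reagents that add atoms: 3-methylbutanoyl chloride, CC(C)CC(=O)Cl
Why: Acylation of the primary allylic alcohol installs the C14 isovalerate of the target at an early stage, since every later step tolerates esters.

Step 7
Reactants: 14 (2Z,6Z)-2-[(4R)-2,2-dimethyl-1,3-dioxolan-4-yl]-7-iodo-6-methylhepta-2,6-dien-1-yl 3-methylbutanoate
Product: 15 (2Z,6Z)-2-[(1R)-1,2-dihydroxyethyl]-7-iodo-6-methylhepta-2,6-dien-1-yl 3-methylbutanoate
Conditions: AcOH/H2O (4:1), 40 °C
Reagents that add atoms: none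
Why: Mild aqueous acid hydrolyses the terminal acetonide and leaves the allylic ester in place.

Step 8
Reactants: 15 (2Z,6Z)-2-[(1R)-1,2-dihydroxyethyl]-7-iodo-6-methylhepta-2,6-dien-1-yl 3-methylbutanoate
Product: 16 (2Z,6Z)-2-[(1R)-1,2-bis(triethylsilyloxy)ethyl]-7-iodo-6-methylhepta-2,6-dien-1-yl 3-methylbutanoate
Conditions: Et3SiOTf, 2,6-lutidine, CH2Cl2, −78 °C
Reagents that add atoms: triethylsilyl trifluoromethanesulfonate, CC[Si](CC)(CC)OS(=O)(=O)C(F)(F)F
Why: Silylation of both hydroxyls; the C9 silyl ether later serves as the non-chelating group for Felkin–Anh control.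

Step 9
Reactants: 16 (2Z,6Z)-2-[(1R)-1,2-bis(triethylsilyloxy)ethyl]-7-iodo-6-methylhepta-2,6-dien-1-yl 3-methylbutanoate
Product: 17 (2Z,6Z)-7-iodo-6-methyl-2-[(1R)-2-oxo-1-(triethylsilyloxy)ethyl]hepta-2,6-dien-1-yl 3-methylbutanoate
Conditions: (COCl)2, DMSO, CH2Cl2, −78 → −30 °C; then Et3N, −78 → −20 °C; used crude
Reagents that add atoms: none
Why: Swern conditions convert a primary triethylsilyl ether directly into the aldehyde (the chlorosulfonium salt removes the primary silyl group as Et3SiCl and the alkoxysulfonium ion is oxidised), while the secondary silyl ether survives, so C8 is unmasked in one operation.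

Step 10
Reactants: 18 methyl acrylate; 19 (tert-butyldimethylsilyloxy)acetaldehyde
Product: 20 methyl 4-[(tert-butyldimethylsilyl)oxy]-3-hydroxy-2-methylidenebutanoate (racemic)
Conditions: DABCO (cat.), MeOH, rt
Reagents that add atoms: none
Why: Morita–Baylis–Hillman reaction; the carbinol stereocentre is removed in step 11, so the racemate suffices.

Step 11
Reactants: 20 methyl 4-[(tert-butyldimethylsilyl)oxy]-3-hydroxy-2-methylidenebutanoate
Product: 21 methyl (2Z)-2-(bromomethyl)-4-[(tert-butyldimethylsilyl)oxy]but-2-enoate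
Conditions: N-bromosuccinimide, Me2S, CH2Cl2, 0 °C → rt
Reagents that add atoms: N-bromosuccinimide, O=C1CCC(=O)N1Br
Why: The bromodimethylsulfonium salt activates the hydroxyl and bromide attacks in SN2' fashion (Corey–Kim-type allylic transposition), which gives the conjugated 2-(bromomethyl)alkenoate with the bromomethyl group cis to the silyloxymethyl group.

Step 12
Reactants: 17 (2Z,6Z)-7-iodo-6-methyl-2-[(1R)-2-oxo-1-(triethylsilyloxy)ethyl]hepta-2,6-dien-1-yl 3-methylbutanoate; 21 methyl (2Z)-2-(bromomethyl)-4-[(tert-butyldimethylsilyl)oxy]but-2-enoate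
Product: 23 methyl (3S,4S,5R,6Z,10Z)-3-{[(tert-butyldimethylsilyl)oxy]methyl}-4-hydroxy-11-iodo-10-methyl-2-methylidene-6-{[(3-methylbutanoyl)oxy]methyl}-5-[(triethylsilyl)oxy]undeca-6,10-dienoate, via allylindium reagent 22 (not isolated)
Conditions: In powder, THF/H2O (1:1), rt
Reagents that add atoms: indium, [In] (in 22)
Why: Barbier-type 2-(alkoxycarbonyl)allylation: the allylindium adds through its γ-carbon in a chair transition state (7,8-syn) and on the aldehyde face anti to the C9 silyloxy group (Felkin–Anh, 8,9-anti), which sets C7 and C8, while esters and the alkenyl iodide are inert to indium.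

Step 13
Reactants: 23 (C8 alcohol from step 12)
Product: 24 methyl (3S,4S,5R,6Z,10Z)-4-[(tert-butyldimethylsilyl)oxy]-3-{[(tert-butyldimethylsilyl)oxy]methyl}-11-iodo-10-methyl-2-methylidene-6-{[(3-methylbutanoyl)oxy]methyl}-5-[(triethylsilyl)oxy]undeca-6,10-dienoate
Conditions: t-BuMe2SiOTf, 2,6-lutidine, CH2Cl2, −78 → 0 °C
Reagents that add atoms: tert-butyldimethylsilyl trifluoromethanesulfonate, CC(C)(C)[Si](C)(C)OS(=O)(=O)C(F)(F)F
Why: Silylation of the hindered C8 hydroxyl with the triflate gives a robust ether that keeps O8 from attacking the C12 ester until the last step.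

Step 14
Reactants: 24 (C8 silyl ether from step 13)
Product: 25 methyl (3S,4S,5R,6Z,10Z)-4-[(tert-butyldimethylsilyl)oxy]-3-{[(tert-butyldimethylsilyl)oxy]methyl}-5-hydroxy-11-iodo-10-methyl-2-methylidene-6-{[(3-methylbutanoyl)oxy]methyl}undeca-6,10-dienoate
Conditions: PPTS (cat.), MeOH/CH2Cl2, 0 °C
Reagents that add atoms: none
Why: Mild acid methanolysis removes the triethylsilyl ether selectively, since it is far more labile than either tert-butyldimethylsilyl ether.

Step 15
Reactants: 25 (C9 alcohol from step 14)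
Product: 26 methyl (3S,4S,5R,6Z,10Z)-5-(acetyloxy)-4-[(tert-butyldimethylsilyl)oxy]-3-{[(tert-butyldimethylsilyl)oxy]methyl}-11-iodo-10-methyl-2-methylidene-6-{[(3-methylbutanoyl)oxy]methyl}undeca-6,10-dienoate
Conditions: Ac2O, pyridine, DMAP (cat.), CH2Cl2, 0 °C
Reagents that add atoms: acetic anhydride, CC(=O)OC(C)=O
Why: Acetylation of the only free hydroxyl installs the C9 acetate of the target.

Step 16
Reactants: 26 (C9 acetate from step 15)
Product: 27 methyl (3S,4S,5R,6Z,10Z)-5-(acetyloxy)-4-[(tert-butyldimethylsilyl)oxy]-3-(hydroxymethyl)-11-iodo-10-methyl-2-methylidene-6-{[(3-methylbutanoyl)oxy]methyl}undeca-6,10-dienoate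
Conditions: HF·pyridine, pyridine, THF, 0 °C; used crude
Reagents that add atoms: none
Why: Buffered HF·pyridine cleaves the primary silyl ether much faster than the hindered secondary one at C8, and the γ-hydroxy ester is used at once so that it does not lactonise.

Step 17
Reactants: 27 (C6 primary alcohol from step 16)
Product: 28 methyl (3R,4S,5R,6Z,10Z)-5-(acetyloxy)-4-[(tert-butyldimethylsilyl)oxy]-3-formyl-11-iodo-10-methyl-2-methylidene-6-{[(3-methylbutanoyl)oxy]methyl}undeca-6,10-dienoate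
Conditions: Dess–Martin periodinane, NaHCO3, CH2Cl2, 0 °C → rt; used crude
Reagents that add atoms: none
Why: Dess–Martin oxidation under buffered, amine-free conditions should give the C6 aldehyde without epimerising C7 or moving the C11=C13 alkene into conjugation.

Step 18
Reactants: 28 (iodoalkenyl aldehyde from step 17)
Product: 31 [(3aS,4S,5R,6Z,10Z,11aR)-5-(acetyloxy)-4-[(tert-butyldimethylsilyl)oxy]-10-methyl-3-methylidene-2-oxo-2,3,3a,4,5,8,9,11a-octahydrocyclodeca[b]furan-6-yl]methyl 3-methylbutanoate, via alkenylchromium dichloride 29 (not isolated), via macrocyclic hydroxy ester 30 (not isolated)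
Conditions: CrCl2 (excess), NiCl2 (cat.), DMSO/THF, high dilution (slow addition of 28), rt; aqueous work-up; then PPTS (cat.), CH2Cl2, rt
Reagents that add atoms: CrCl2, Cl[Cr]Cl (in 29)
Why: Zerovalent nickel (from NiCl2 and CrCl2) inserts into the C5–iodine bond with retention of the Z geometry, transmetalation gives the alkenylchromium dichloride 29, and this adds to the C6 aldehyde; the trivalent-chromium alkoxide (hydroxy ester 30 after work-up) then attacks the C12 methyl ester and expels methanol. The closest known reaction type is the Nozaki–Hiyama–Kishi macrocyclisation of iodoalkenyl aldehydes to medium-ring allylic alcohols, followed by the usual lactonisation of a γ-hydroxy α-methylene ester. The ten-membered carbocycle closes by 10-exo-trig addition to the aldehyde and the five-membered lactone by 5-exo-trig acyl substitution. C6 is controlled by C7 and C8: in the cyclic transition state the C7–C11 bond should lie anti to the incoming C5 and the chromium-bound oxygen should point outward next to H7, away from C8 and its silyloxy group (1,3-anti to O8), which gives 6R and hence the trans-fused lactone. The step needs selectivity for the aldehyde over three ester groups (two of them allylic), which organochromium reagents provide, and ring closure over oligomerisation, which high dilution and the two cis alkenes of the tether (C1=C10, C4=C5) favour. It also needs C7 to stay intact, which the non-basic medium should ensure.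

Step 19
Reactants: 31 (C8 silyl ether of the target)
Product: 32 [(3aR,4S,5R,6Z,10Z,11aR)-5-(acetyloxy)-4-hydroxy-10-methyl-3-methylidene-2-oxo-2,3,3a,4,5,8,9,11a-octahydrocyclodeca[b]furan-6-yl]methyl 3-methylbutanoate (target)
Conditions: HF·pyridine, THF, 0 °C → rt
Reagents that add atoms: none
Why: Acidic fluoride cleaves the hindered secondary silyl ether and frees the C8 hydroxyl under conditions that should cause neither acetyl migration nor addition to the methylene lactone.

**Compound list**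

1 | 2-(2-bromoethyl)-1,3-dioxolane | BrCCC1OCCO1 | starting material
2 | propyne | CC#C | starting material
3 | [2-(1,3-dioxolan-2-yl)ethyl]magnesium bromide | Br[Mg]CCC1OCCO1 | intermediate
4 | [2-(1,3-dioxolan-2-yl)ethyl]copper (as its MgBr2·SMe2 complex) | [Cu]CCC1OCCO1 | intermediate
5 | [(1Z)-4-(1,3-dioxolan-2-yl)-2-methylbut-1-en-1-yl]copper | [Cu]/C=C(/C)CCC1OCCO1 | intermediate
6 | 2-[(3Z)-4-iodo-3-methylbut-3-en-1-yl]-1,3-dioxolane | I/C=C(/C)CCC1OCCO1 | intermediate
7 | (4Z)-5-iodo-4-methylpent-4-enal | O=CCC/C(C)=C\I | intermediate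
8 | methyl 2-[(4R)-2,2-dimethyl-1,3-dioxolan-4-yl]acetate | COC(=O)C[C@@H]1COC(C)(C)O1 | starting material
9 | lithium enolate of 8 | COC(O[Li])=C[C@@H]1COC(C)(C)O1 | intermediate
10 | methyl (6Z)-2-[(4R)-2,2-dimethyl-1,3-dioxolan-4-yl]-3-hydroxy-7-iodo-6-methylhept-6-enoate (C2/C3 mixture) | COC(=O)C([C@@H]1COC(C)(C)O1)C(O)CC/C(C)=C\I | intermediate
11 | methyl (6Z)-2-[(4R)-2,2-dimethyl-1,3-dioxolan-4-yl]-7-iodo-3-(methanesulfonyloxy)-6-methylhept-6-enoate | COC(=O)C([C@@H]1COC(C)(C)O1)C(OS(C)(=O)=O)CC/C(C)=C\I | intermediate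
12 | methyl (2E,6Z)-2-[(4R)-2,2-dimethyl-1,3-dioxolan-4-yl]-7-iodo-6-methylhepta-2,6-dienoate | COC(=O)/C(=C/CC/C(C)=C\I)[C@@H]1COC(C)(C)O1 | intermediate
13 | (2Z,6Z)-2-[(4R)-2,2-dimethyl-1,3-dioxolan-4-yl]-7-iodo-6-methylhepta-2,6-dien-1-ol | OC/C(=C/CC/C(C)=C\I)[C@@H]1COC(C)(C)O1 | intermediate
14 | (2Z,6Z)-2-[(4R)-2,2-dimethyl-1,3-dioxolan-4-yl]-7-iodo-6-methylhepta-2,6-dien-1-yl 3-methylbutanoate | CC(C)CC(=O)OC/C(=C/CC/C(C)=C\I)[C@@H]1COC(C)(C)O1 | intermediate
15 | (2Z,6Z)-2-[(1R)-1,2-dihydroxyethyl]-7-iodo-6-methylhepta-2,6-dien-1-yl 3-methylbutanoate | CC(C)CC(=O)OC/C(=C/CC/C(C)=C\I)[C@@H](O)CO | intermediate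
16 | (2Z,6Z)-2-[(1R)-1,2-bis(triethylsilyloxy)ethyl]-7-iodo-6-methylhepta-2,6-dien-1-yl 3-methylbutanoate | CC(C)CC(=O)OC/C(=C/CC/C(C)=C\I)[C@@H](O[Si](CC)(CC)CC)CO[Si](CC)(CC)CC | intermediate
17 | (2Z,6Z)-7-iodo-6-methyl-2-[(1R)-2-oxo-1-(triethylsilyloxy)ethyl]hepta-2,6-dien-1-yl 3-methylbutanoate | CC(C)CC(=O)OC/C(=C/CC/C(C)=C\I)[C@@H](O[Si](CC)(CC)CC)C=O | intermediate
18 | methyl acrylate | C=CC(=O)OC | starting material
19 | (tert-butyldimethylsilyloxy)acetaldehyde | O=CCO[Si](C)(C)C(C)(C)C | starting material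
20 | methyl 4-[(tert-butyldimethylsilyl)oxy]-3-hydroxy-2-methylidenebutanoate (racemic) | COC(=O)C(=C)C(O)CO[Si](C)(C)C(C)(C)C | intermediate
21 | methyl (2Z)-2-(bromomethyl)-4-[(tert-butyldimethylsilyl)oxy]but-2-enoate | COC(=O)/C(CBr)=C/CO[Si](C)(C)C(C)(C)C | intermediate
22 | allylindium reagent from 21 (monovalent indium, indium on the former CH2Br carbon) | COC(=O)/C(C[In])=C/CO[Si](C)(C)C(C)(C)C | intermediate
23 | methyl (3S,4S,5R,6Z,10Z)-3-{[(tert-butyldimethylsilyl)oxy]methyl}-4-hydroxy-11-iodo-10-methyl-2-methylidene-6-{[(3-methylbutanoyl)oxy]methyl}-5-[(triethylsilyl)oxy]undeca-6,10-dienoate | I/C=C(/C)CC/C=C(/COC(=O)CC(C)C)[C@@H](O[Si](CC)(CC)CC)[C@@H](O)[C@@H](C(=C)C(=O)OC)CO[Si](C)(C)C(C)(C)C | intermediate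
24 | methyl (3S,4S,5R,6Z,10Z)-4-[(tert-butyldimethylsilyl)oxy]-3-{[(tert-butyldimethylsilyl)oxy]methyl}-11-iodo-10-methyl-2-methylidene-6-{[(3-methylbutanoyl)oxy]methyl}-5-[(triethylsilyl)oxy]undeca-6,10-dienoate | I/C=C(/C)CC/C=C(/COC(=O)CC(C)C)[C@@H](O[Si](CC)(CC)CC)[C@@H](O[Si](C)(C)C(C)(C)C)[C@@H](C(=C)C(=O)OC)CO[Si](C)(C)C(C)(C)C | intermediate
25 | methyl (3S,4S,5R,6Z,10Z)-4-[(tert-butyldimethylsilyl)oxy]-3-{[(tert-butyldimethylsilyl)oxy]methyl}-5-hydroxy-11-iodo-10-methyl-2-methylidene-6-{[(3-methylbutanoyl)oxy]methyl}undeca-6,10-dienoate | I/C=C(/C)CC/C=C(/COC(=O)CC(C)C)[C@@H](O)[C@@H](O[Si](C)(C)C(C)(C)C)[C@@H](C(=C)C(=O)OC)CO[Si](C)(C)C(C)(C)C | intermediate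
26 | methyl (3S,4S,5R,6Z,10Z)-5-(acetyloxy)-4-[(tert-butyldimethylsilyl)oxy]-3-{[(tert-butyldimethylsilyl)oxy]methyl}-11-iodo-10-methyl-2-methylidene-6-{[(3-methylbutanoyl)oxy]methyl}undeca-6,10-dienoate | I/C=C(/C)CC/C=C(/COC(=O)CC(C)C)[C@@H](OC(C)=O)[C@@H](O[Si](C)(C)C(C)(C)C)[C@@H](C(=C)C(=O)OC)CO[Si](C)(C)C(C)(C)C | intermediate
27 | methyl (3S,4S,5R,6Z,10Z)-5-(acetyloxy)-4-[(tert-butyldimethylsilyl)oxy]-3-(hydroxymethyl)-11-iodo-10-methyl-2-methylidene-6-{[(3-methylbutanoyl)oxy]methyl}undeca-6,10-dienoate | I/C=C(/C)CC/C=C(/COC(=O)CC(C)C)[C@@H](OC(C)=O)[C@@H](O[Si](C)(C)C(C)(C)C)[C@@H](C(=C)C(=O)OC)CO | intermediate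
28 | methyl (3R,4S,5R,6Z,10Z)-5-(acetyloxy)-4-[(tert-butyldimethylsilyl)oxy]-3-formyl-11-iodo-10-methyl-2-methylidene-6-{[(3-methylbutanoyl)oxy]methyl}undeca-6,10-dienoate | I/C=C(/C)CC/C=C(/COC(=O)CC(C)C)[C@@H](OC(C)=O)[C@@H](O[Si](C)(C)C(C)(C)C)[C@@H](C(=C)C(=O)OC)C=O | intermediate
29 | alkenylchromium dichloride from 28 (CrCl2 in place of iodine at C5, Z retained) | Cl[Cr](Cl)/C=C(/C)CC/C=C(/COC(=O)CC(C)C)[C@@H](OC(C)=O)[C@@H](O[Si](C)(C)C(C)(C)C)[C@@H](C(=C)C(=O)OC)C=O | intermediate
30 | methyl 2-[(1S,2R,3Z,7Z,9R,10S)-9-(acetyloxy)-10-[(tert-butyldimethylsilyl)oxy]-2-hydroxy-4-methyl-8-{[(3-methylbutanoyl)oxy]methyl}cyclodeca-3,7-dien-1-yl]prop-2-enoate | O[C@@H]1/C=C(/C)CC/C=C(/COC(=O)CC(C)C)[C@@H](OC(C)=O)[C@@H](O[Si](C)(C)C(C)(C)C)[C@H]1C(=C)C(=O)OC | intermediate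
31 | [(3aS,4S,5R,6Z,10Z,11aR)-5-(acetyloxy)-4-[(tert-butyldimethylsilyl)oxy]-10-methyl-3-methylidene-2-oxo-2,3,3a,4,5,8,9,11a-octahydrocyclodeca[b]furan-6-yl]methyl 3-methylbutanoate | C=C1C(=O)O[C@@H]2/C=C(/C)CC/C=C(/COC(=O)CC(C)C)[C@@H](OC(C)=O)[C@@H](O[Si](C)(C)C(C)(C)C)[C@@H]12 | intermediate
32 | [(3aR,4S,5R,6Z,10Z,11aR)-5-(acetyloxy)-4-hydroxy-10-methyl-3-methylidene-2-oxo-2,3,3a,4,5,8,9,11a-octahydrocyclodeca[b]furan-6-yl]methyl 3-methylbutanoate | C=C1C(=O)O[C@@H]2/C=C(/C)CC/C=C(/COC(=O)CC(C)C)[C@@H](OC(C)=O)[C@@H](O)[C@@H]12 | target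

**Count and risks**

Total steps: 19. Longest linear sequence: 17 (steps 1–9 and 12–19; steps 10–11 make the side fragment 21).

Steps most likely to fail:

1. Step 18: poor facial selectivity at C6 in the ring closure, that is attack on the other aldehyde face to give the 6S alkoxide. The fallback sets out from 28: the cyclisation is worked up without acid, and the 6S alcohol, methyl 2-[(1S,2S,3Z,7Z,9R,10S)-9-(acetyloxy)-10-[(tert-butyldimethylsilyl)oxy]-2-hydroxy-4-methyl-8-{[(3-methylbutanoyl)oxy]methyl}cyclodeca-3,7-dien-1-yl]prop-2-enoate F1, is isolated as the open hydroxy ester, since its lactonisation would need a cis ring fusion and should be slow. Mitsunobu inversion (ClCH2CO2H, PPh3, diisopropyl azodicarboxylate, toluene, 0 °C) should give the 6R chloroacetate F2. Thiourea (EtOH, 50 °C) removes the chloroacetyl group selectively beside acetate and isovalerate and gives 30, where the route is rejoined; 30 lactonises to 31 as in step 18.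

2. Step 12: erosion of the Felkin–Anh or the syn selectivity in the open aqueous Barbier process, or loss of the C9 silyl group in the aqueous medium. The fallback sets out from 20: acetylation (Ac2O, pyridine, DMAP) gives methyl 3-(acetyloxy)-4-[(tert-butyldimethylsilyl)oxy]-2-methylidenebutanoate F3. Copper-catalysed SN2' borylation (B2pin2, CuCl cat., KOAc cat., DMF) gives the allylboronate methyl (2E)-4-[(tert-butyldimethylsilyl)oxy]-2-[(4,4,5,5-tetramethyl-1,3,2-dioxaborolan-2-yl)methyl]but-2-enoate F4, in which the boron-bearing CH2 is cis to the silyloxymethyl group. Its anhydrous allylboration of 17 (toluene, 50 °C) goes through a closed six-membered transition state, which turns that geometry into the 7,8-syn relationship and keeps the 8,9-anti preference, and gives the O-boryl adduct F5. Aqueous NaHCO3 work-up gives 23, where the route is rejoined.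

3. Step 9: epimerisation at C9 or migration of the C1=C10 alkene into conjugation while the α-silyloxy aldehyde is formed in the presence of amine base. The fallback sets out from 16: selective methanolysis of the primary silyl ether (PPTS, MeOH/CH2Cl2, −10 °C) gives the primary alcohol (2Z,6Z)-2-[(1R)-2-hydroxy-1-(triethylsilyloxy)ethyl]-7-iodo-6-methylhepta-2,6-dien-1-yl 3-methylbutanoate F6. Oxidation with Dess–Martin periodinane in CH2Cl2 without any amine gives 17, where the route is rejoined.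

Further compounds
F1 | step 18 | methyl 2-[(1S,2S,3Z,7Z,9R,10S)-9-(acetyloxy)-10-[(tert-butyldimethylsilyl)oxy]-2-hydroxy-4-methyl-8-{[(3-methylbutanoyl)oxy]methyl}cyclodeca-3,7-dien-1-yl]prop-2-enoate | O[C@H]1/C=C(/C)CC/C=C(/COC(=O)CC(C)C)[C@@H](OC(C)=O)[C@@H](O[Si](C)(C)C(C)(C)C)[C@H]1C(=C)C(=O)OC
F2 | step 18 | methyl 2-[(1S,2R,3Z,7Z,9R,10S)-9-(acetyloxy)-10-[(tert-butyldimethylsilyl)oxy]-2-[(chloroacetyl)oxy]-4-methyl-8-{[(3-methylbutanoyl)oxy]methyl}cyclodeca-3,7-dien-1-yl]prop-2-enoate | ClCC(=O)O[C@@H]1/C=C(/C)CC/C=C(/COC(=O)CC(C)C)[C@@H](OC(C)=O)[C@@H](O[Si](C)(C)C(C)(C)C)[C@H]1C(=C)C(=O)OC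
F3 | step 12 | methyl 3-(acetyloxy)-4-[(tert-butyldimethylsilyl)oxy]-2-methylidenebutanoate | COC(=O)C(=C)C(OC(C)=O)CO[Si](C)(C)C(C)(C)C
F4 | step 12 | methyl (2E)-4-[(tert-butyldimethylsilyl)oxy]-2-[(4,4,5,5-tetramethyl-1,3,2-dioxaborolan-2-yl)methyl]but-2-enoate | COC(=O)/C(CB1OC(C)(C)C(C)(C)O1)=C/CO[Si](C)(C)C(C)(C)C
F5 | step 12 | methyl (3S,4S,5R,6Z,10Z)-3-{[(tert-butyldimethylsilyl)oxy]methyl}-11-iodo-10-methyl-2-methylidene-6-{[(3-methylbutanoyl)oxy]methyl}-4-[(4,4,5,5-tetramethyl-1,3,2-dioxaborolan-2-yl)oxy]-5-[(triethylsilyl)oxy]undeca-6,10-dienoate | I/C=C(/C)CC/C=C(/COC(=O)CC(C)C)[C@@H](O[Si](CC)(CC)CC)[C@@H](OB1OC(C)(C)C(C)(C)O1)[C@@H](C(=C)C(=O)OC)CO[Si](C)(C)C(C)(C)C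
F6 | step 9 | (2Z,6Z)-2-[(1R)-2-hydroxy-1-(triethylsilyloxy)ethyl]-7-iodo-6-methylhepta-2,6-dien-1-yl 3-methylbutanoate | CC(C)CC(=O)OC/C(=C/CC/C(C)=C\I)[C@@H](O[Si](CC)(CC)CC)CO
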